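**Assumption:** andrographolide (bulk plant isolate, catalogue chemical) is taken as an admissible cheap commercial starting material. Locants follow labdane numbering (C3 carbinol, C4 quaternary with C19 = CH2O, C8/C17, side chain C11–C16).

## Retrosynthetic overview

1. Target 14 ⇐ silyl ether 13 (desilylation) ⇐ 3-ketone 9 (equatorial hydride delivery, then acetylation) ⇐ Δ8(17) ester 7 (exo→endo alkene isomerisation, C3 oxidation).
2. Key disconnection C12–C13: ester 7 ⇐ C12 aldehyde 3, used as its N–H hydrazone (latent carbanion at the former carbonyl carbon), plus methyl crotonate. Loss of N2 leaves C12 as CH2 and creates C13.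
3. Aldehyde 3 ⇐ oxidative excision of the C12=C13 alkylidene-lactone of 19-O-TBS-andrographolide 2 ⇐ andrographolide 1.
4. Rings: both six-membered rings, with C4, C5, C9, C10 and the C19 oxygen, are taken intact from andrographolide. No ring is formed in the route; only C3 is inverted and the alkene moved.

## Route

Step 1
Reactants: 1 andrographolide
Product: 2 19-O-(tert-butyldimethylsilyl)andrographolide
Conditions: TBSCl (1.1 equiv), imidazole, DMF, 0 °C
Reagents that add atoms: tert-butyldimethylsilyl chloride, CC(C)(C)[Si](C)(C)Cl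
Why: Selective silylation of the only primary hydroxyl (C19) over the two secondary ones; no stereocentre is touched.

Step 2
Reactants: 2 19-O-TBS-andrographolide
Product: 3 (3R,4R,5S,9R,10S)-19-TBSO-3-hydroxy-13,14,15,16-tetranor-ent-labd-8(17)-en-12-al (CH2CHO on C9)
Conditions: KMnO4 (1.3 equiv), THF/H2O, –10 °C
Reagents that add atoms: potassium permanganate, [K+].[O-][Mn](=O)(=O)=O
Why: Permanganate oxidative alkene cleavage (cyclic manganate ester, then C–C scission) should take the conjugated, electron-poor and sterically open C12=C13 bond ahead of the 8(17)-methylene shielded by the axial C10 methyl, excising the lactone carbons.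

Step 3
Reactants: 3 C12 aldehyde, 4 hydrazine hydrate, 5 methyl (E)-crotonate
Product: 7 methyl (3R,4R,5S,9R,10S,13R)-19-TBSO-3-hydroxy-ent-labd-8(17)-en-15-oate, via hydrazone 6 (not isolated)
Conditions: 4 (1.2 equiv), THF, rt, 1 h; then 5 (3 equiv), [Ru(p-cymene)Cl2]2 (2.5 mol%), Me-BPE (5 mol%), K3PO4, CsF, THF, 50 °C
Reagents that add atoms: none
Why: Proposed new method: the N–H hydrazone, deprotonated on Ru(II) bearing an electron-rich chelating bisphosphine, acts as a latent alkyl carbanion at the former carbonyl carbon C12 and adds to the β-carbon of the Ru-bound crotonate through a cyclic transition state with loss of N2, joining two normally electrophilic carbons and leaving C12 as CH2 (closest known reaction: the Ru/dmpe-catalysed Wolff–Kishner-type conjugate addition of aldehyde hydrazones to unsaturated esters, a carbonyl umpolung); new here are the functionalised aliphatic aldehyde and the replacement of dmpe by its C2-symmetric analogue Me-BPE, whose phospholane quadrants are expected to differentiate the crotonate faces and set C13 (R) under catalyst control because the nearest substrate stereocentre (C9) is remote, the ligand antipode that gives 13R being fixed in one model run.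

Step 4
Reactants: 7 Δ8(17) methyl ester
Product: 8 methyl (3R,4R,5S,9R,10S,13R)-19-TBSO-3-hydroxy-ent-labd-7-en-15-oate
Conditions: Co(salen-tBu,tBu)Cl (5 mol%), PhSiH3 (5 mol%), benzene, rt
Reagents that add atoms: none
Why: Cobalt-hydride hydrogen-atom-transfer olefin isomerisation: reversible H• addition at C17 gives the tertiary C8 radical, and back-abstraction at the accessible C7–H rather than the hindered C9–H gives the trisubstituted Δ7 alkene, which does not re-enter the cycle; no stereocentre changes.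

Step 5
Reactants: 8 Δ7 hydroxy ester
Product: 9 methyl (4R,5S,9R,10S,13R)-19-TBSO-3-oxo-ent-labd-7-en-15-oate
Conditions: Dess–Martin periodinane (1.3 equiv), CH2Cl2, rt
Reagents that add atoms: none
Why: Dess–Martin oxidation of the secondary alcohol; C4 is quaternary and O19 is silylated, so neither epimerisation, β-elimination nor retro-aldol is possible.

Step 6
Reactants: 9 3-ketone
Product: 11 (3S,4R,5S,9R,10S,13R)-19-TBSO-3-hydroxy-ent-labd-7-en-15-oic acid, via hydroxy ester 10 (not isolated)
Conditions: K-Selectride (1.5 equiv), THF, –78 → –40 °C; then MeOH, 3 M NaOH, 30% H2O2, 0 → 40 °C; then 1 M HCl to pH 3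
Reagents that add atoms: sodium hydroxide, [Na+].[OH-]
Why: The bulky trialkylborohydride attacks the C3 ketone equatorially, as in 4,4-disubstituted 3-oxo terpenoids, giving the axial 3S alcohol trans to the C10 methyl, and the alkaline peroxide work-up oxidises the borane and saponifies the unhindered methyl ester (Selectride reduction, ester hydrolysis).

Step 7
Reactants: 11 hydroxy acid
Product: 13 (3S,4R,5S,9R,10S,13R)-3-acetoxy-19-TBSO-ent-labd-7-en-15-oic acid, via mixed anhydride 12 (not isolated)
Conditions: Ac2O (5 equiv), DMAP (0.3 equiv), pyridine, 40 °C; then H2O/THF, rt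
Reagents that add atoms: acetic anhydride, CC(=O)OC(C)=O; water, O
Why: DMAP-catalysed acyl transfer acetylates the hindered axial 3-OH, and the carboxylic mixed anhydride formed alongside is hydrolysed back to the acid on aqueous quench; configuration at C3 is retained.

Step 8
Reactants: 13 silyl ether acid
Product: 14 target, (3S,4R,5S,9R,10S,13R)-3-acetoxy-19-hydroxy-ent-labd-7-en-15-oic acid
Conditions: HF·pyridine, pyridine, THF, 0 °C → rt
Reagents that add atoms: none
Why: Fluoride-driven desilylation frees the C19 alcohol without touching the acetate or the alkene, and acetyl migration is excluded because the 3-OAc and the C4–CH2OH are trans-diaxial.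

## Compound list

1 | andrographolide, (3R,4R,5S,9R,10S,14S)-3,14,19-trihydroxy-ent-labda-8(17),12E-dien-16,15-olide | O[C@@H]1CC[C@]2(C)[C@H](CCC(=C)[C@H]2C/C=C2/C(=O)OC[C@H]2O)[C@]1(C)CO | starting material
2 | 19-O-TBS-andrographolide | O[C@@H]1CC[C@]2(C)[C@H](CCC(=C)[C@H]2C/C=C2/C(=O)OC[C@H]2O)[C@]1(C)CO[Si](C)(C)C(C)(C)C | intermediate
3 | (3R,4R,5S,9R,10S)-19-TBSO-3-hydroxy-13,14,15,16-tetranor-ent-labd-8(17)-en-12-al | O[C@@H]1CC[C@]2(C)[C@H](CCC(=C)[C@H]2CC=O)[C@]1(C)CO[Si](C)(C)C(C)(C)C | intermediate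
4 | hydrazine hydrate | NN.O | starting material
5 | methyl (E)-crotonate | C/C=C/C(=O)OC | starting material
6 | N–H hydrazone of aldehyde 3 | O[C@@H]1CC[C@]2(C)[C@H](CCC(=C)[C@H]2CC=NN)[C@]1(C)CO[Si](C)(C)C(C)(C)C | intermediate (not isolated)
7 | methyl (3R,4R,5S,9R,10S,13R)-19-TBSO-3-hydroxy-ent-labd-8(17)-en-15-oate | O[C@@H]1CC[C@]2(C)[C@H](CCC(=C)[C@H]2CC[C@@H](C)CC(=O)OC)[C@]1(C)CO[Si](C)(C)C(C)(C)C | intermediate
8 | methyl (3R,4R,5S,9R,10S,13R)-19-TBSO-3-hydroxy-ent-labd-7-en-15-oate | O[C@@H]1CC[C@]2(C)[C@H](CC=C(C)[C@H]2CC[C@@H](C)CC(=O)OC)[C@]1(C)CO[Si](C)(C)C(C)(C)C | intermediate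
9 | methyl (4R,5S,9R,10S,13R)-19-TBSO-3-oxo-ent-labd-7-en-15-oate | O=C1CC[C@]2(C)[C@H](CC=C(C)[C@H]2CC[C@@H](C)CC(=O)OC)[C@]1(C)CO[Si](C)(C)C(C)(C)C | intermediate
10 | methyl (3S,4R,5S,9R,10S,13R)-19-TBSO-3-hydroxy-ent-labd-7-en-15-oate (axial 3-OH) | O[C@H]1CC[C@]2(C)[C@H](CC=C(C)[C@H]2CC[C@@H](C)CC(=O)OC)[C@]1(C)CO[Si](C)(C)C(C)(C)C | intermediate (not isolated)
11 | (3S,4R,5S,9R,10S,13R)-19-TBSO-3-hydroxy-ent-labd-7-en-15-oic acid | O[C@H]1CC[C@]2(C)[C@H](CC=C(C)[C@H]2CC[C@@H](C)CC(=O)O)[C@]1(C)CO[Si](C)(C)C(C)(C)C | intermediate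
12 | acetic mixed anhydride of 3-O-acetyl-11 | CC(=O)O[C@H]1CC[C@]2(C)[C@H](CC=C(C)[C@H]2CC[C@@H](C)CC(=O)OC(C)=O)[C@]1(C)CO[Si](C)(C)C(C)(C)C | intermediate (not isolated)
13 | (3S,4R,5S,9R,10S,13R)-3-acetoxy-19-TBSO-ent-labd-7-en-15-oic acid | CC(=O)O[C@H]1CC[C@]2(C)[C@H](CC=C(C)[C@H]2CC[C@@H](C)CC(=O)O)[C@]1(C)CO[Si](C)(C)C(C)(C)C | intermediate
14 | (3S,4R,5S,9R,10S,13R)-3-acetoxy-19-hydroxy-ent-labd-7-en-15-oic acid | CC(=O)O[C@H]1CC[C@]2(C)[C@H](CC=C(C)[C@H]2CC[C@@H](C)CC(=O)O)[C@]1(C)CO | target

## Step count and risks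

Total steps: 8. Longest linear sequence: 8 (from andrographolide).

The three steps most likely to fail:

**Step 3 (conversion and C13 control in the hydrazone conjugate addition).** The fallback is a classical Corey–Seebach acyl-anion sequence that sets out from aldehyde 3. Propane-1,3-dithiol with catalytic iodine gives the 1,3-dithiane of the aldehyde F2. Double deprotonation (t-BuLi, 2.2 equiv, THF/HMPA, –78 °C; the 3-OH rides as its alkoxide) and 1,4-addition to purchased (S)-4-benzyl-3-[(E)-crotonoyl]oxazolidin-2-one gives the dithiane imide adduct F3, with C13 set by the auxiliary (the antipodal auxiliary is used if the sense is opposite). Deactivated Raney nickel in ethanol removes the sulfur to give the desulfurised imide F4. NaOMe in MeOH at 0 °C releases the auxiliary, and the sequence comes back to the route at compound 7.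

**Step 2 (chemoselectivity of permanganate between C12=C13 and the 8(17)-methylene, and over-oxidation of the aldehyde).** The fallback sets out from compound 2. MnO2 in CH2Cl2 oxidises only the allylic 14-OH and gives the 14-oxo alkylidene-furandione F1, formally the Knoevenagel adduct of aldehyde 3 with tetronic acid. Hydrazine hydrate (2.2 equiv, THF, 0 °C) adds at C12 and expels tetronate (retro-Knoevenagel transimination). This comes back to the route at hydrazone 6, which enters the ruthenium stage of step 3 directly.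

**Step 4 (Δ7 versus Δ8(9) regiochemistry of the radical isomerisation).** The fallback fixes the regiochemistry by a reductive allylic transposition and sets out from compound 7. Catalytic SeO2 with t-BuOOH hydroxylates the only accessible allylic methylene and gives the 7-hydroxy-8(17)-ene F5. Mitsunobu reaction with 2-nitrobenzenesulfonylhydrazide (PPh3, DEAD, N-methylmorpholine, –30 °C) gives the N-allylic sulfonylhydrazine F6. On warming this loses the sulfinic acid to the allylic diazene F7, which extrudes N2 in a retro-ene step that delivers hydrogen to C17 and moves the double bond to C7=C8. It comes back to the route at compound 8.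

## Further compounds

F1 | step 2 | 19-O-TBS-14-oxoandrographolide (3-alkylidenefuran-2,4-dione) | O[C@@H]1CC[C@]2(C)[C@H](CCC(=C)[C@H]2C/C=C2/C(=O)OCC2=O)[C@]1(C)CO[Si](C)(C)C(C)(C)C
F2 | step 3 | 1,3-dithiane of aldehyde 3 | O[C@@H]1CC[C@]2(C)[C@H](CCC(=C)[C@H]2CC3SCCCS3)[C@]1(C)CO[Si](C)(C)C(C)(C)C
F3 | step 3 | dithiane imide adduct (C12 dithioketal, C13 as in 7, (S)-4-benzyloxazolidinone imide) | O[C@@H]1CC[C@]2(C)[C@H](CCC(=C)[C@H]2CC3(SCCCS3)[C@@H](C)CC(=O)N4[C@@H](Cc5ccccc5)COC4=O)[C@]1(C)CO[Si](C)(C)C(C)(C)C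
F4 | step 3 | desulfurised imide (13R) | O[C@@H]1CC[C@]2(C)[C@H](CCC(=C)[C@H]2CC[C@@H](C)CC(=O)N3[C@@H](Cc4ccccc4)COC3=O)[C@]1(C)CO[Si](C)(C)C(C)(C)C
F5 | step 4 | methyl (7S)-19-TBSO-3,7-dihydroxy-ent-labd-8(17)-en-15-oate (axial 7-OH) | O[C@@H]1CC[C@]2(C)[C@H](C[C@H](O)C(=C)[C@H]2CC[C@@H](C)CC(=O)OC)[C@]1(C)CO[Si](C)(C)C(C)(C)C
F6 | step 4 | C7 N-(2-nitrobenzenesulfonyl)hydrazine (inverted at C7) | O[C@@H]1CC[C@]2(C)[C@H](C[C@@H](N(N)S(=O)(=O)c3ccccc3[N+](=O)[O-])C(=C)[C@H]2CC[C@@H](C)CC(=O)OC)[C@]1(C)CO[Si](C)(C)C(C)(C)C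
F7 | step 4 | C7 allylic diazene | O[C@@H]1CC[C@]2(C)[C@H](C[C@@H](N=N)C(=C)[C@H]2CC[C@@H](C)CC(=O)OC)[C@]1(C)CO[Si](C)(C)C(C)(C)C
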